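Late in the epsilon run the left-handed substrate reads 0.3% at 2.00 min, inside the scatter of 0.3 percentage points, so you cannot read the excess there; you have to reckon it.

all flasks: left-handed substrate 0.30 M; right-handed substrate 0.30 M

| run | reagent | free catalyst | remark | time |
|---|---|---|---|---|
| epsilon | 0.90 M | 0.42 mM | run made earlier |  |
| gamma | 0.90 M | 0.95 mM | run made earlier |  |
| theta | 1.4 M | 0.63 mM | run made earlier |  |
| flask | 0.900 M | 0.63 mM |  | 2.0 min |

| run | time / min | right-handed substrate / % | left-handed substrate / % | left-handed product / % |
|---|---|---|---|---|
| epsilon | 0.667 | 17.0 | 3.3 | 47.1 |
| epsilon | 1.33 | 10.9 | 0.7 | 49.2 |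
| epsilon | 2.00 | 8.1 | 0.3 | 49.9 |
| epsilon | 2.50 | 6.9 | 0.6 | 49.6 |
| gamma | 0.333 | 14.2 | 1.6 | 48.6 |
| gamma | 0.833 | 5.5 | 1.1 | 49.9 |
| gamma | 1.50 | 2.1 | 0 | 50.3 |
| gamma | 2.50 | 1.7 | 0 | 50.3 |
| theta | 0.667 | 3.7 | 0 | 50.3 |
| theta | 1.33 | 1.2 | 0 | 50.5 |
| theta | 2.00 | 1.0 | 0 | 50.3 |
| theta | 2.50 | 0 | 0.3 | 50.0 |

(standard deviation of a reading: 0.3 percentage points)

- free catalyst is single-handed; left-handed substrate and right-handed substrate are mirror images of each other, charged as a racemate, each of them at the stated concentration
- the numbers in the tables scatter with a standard deviation of 0.3 points

- whether the excess of right-handed substrate over left-handed substrate among what is left of the two reaches 95% by 2.0 min (yes / no)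
- the highest excess of right-handed substrate over left-handed substrate among what is left of the two up to 2.0 min

Fold the readings into one number, the selectivity factor: the logarithmic loss of left-handed substrate divided by that of right-handed substrate. The first epsilon reading, where the left-handed substrate stands highest above the scatter, gives 2.52. If both hands meet the same catalyst and reagent, then when c(right-handed substrate) has fallen to a fraction f of its charge, the ratio c(left-handed substrate)/c(right-handed substrate) is f to the power s minus one, however the catalyst and reagent change. So 95% excess needs the right-handed substrate down to 4.49% of both charged.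

But this number gives the target, not the time. For that, take the exposure ln(charge/left): 1.82 for epsilon at 2.00 min and 3.17 for gamma at 1.50 min. My interpolation on logarithmic catalyst gives the flask 2.49, so 4.14% is left, less than the target, and the excess is 95.6%: a narrow yes.

The forecast says yes with a top of 97.5%, higher than my figure, and reasons “so there is no sign of racemisation and the excess should rise steadily”.

The flask gives yes, with a top of 96.1%. The excess reaches 95% at 1.71 min, with 4.58% of right-handed substrate left.

    reagent + free catalyst + left-handed substrate → free catalyst + left-handed product (k = 380 /M²/s)
    reagent + free catalyst + right-handed substrate → free catalyst + right-handed product (k = 150 /M²/s)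
    2 reagent → self-condensation product (k = 0.00670 /M/s)
    free catalyst → spent catalyst (k = 0.00480 /s)

Put the flask's 3.87% of right-handed substrate at 2.00 min into s, and you get 96.0%. So the excess follows how far the right-handed substrate has gone, and its own step carries the part reacted at 2.00 min from 50.0% to 96.1%. Self-condensation, which slows that step, is a part of what holds the excess down, beside the 43.8% of catalyst spent by 2.00 min: self-condensation costs 2.7 points of excess. The simulated run without that step has 98.3% reacted, and s turns what remains into 98.8%; that run stands at 98.9%.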